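The data are calculated for substances that don't exist; the scatter is artificial.

Teal shows 14.7% target at 3.00 min, and the question is how much of that survives to 25 min.

the same everywhere: catalyst 40 µM

|  | starting material | coupling partner | remark | time |
|---|---|---|---|---|
| teal | 20 mM | 10 mM | the very flask that is asked about, followed so far |  |
| red | 40 mM | 10 mM | run made earlier |  |
| flask | 20 mM | 10.0 mM |  | 25 min |

| run | time / min | target / % | starting material / % |
|---|---|---|---|
| teal | 0.250 | 4.9 | 91.7 |
| teal | 0.500 | 9.0 | 86.0 |
| teal | 1.33 | 13.3 | 74.4 |
| teal | 3.00 | 14.7 | 66.9 |
| red | 2.50 | 11.0 | 79.1 |
| red | 5.00 | 8.2 | 80.0 |
| red | 8.00 | 6.6 | 80.4 |
| red | 10.0 | 6.8 | 80.4 |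

(readings scatter by 0.5 percentage points)

- amount of target in the flask at 25 min, in percent of the starting material charged
- amount of starting material in the flask at 25 min, in percent of the starting material charged
- concentration of coupling partner at 25 min, in mM

- the analysis behind the earlier runs scatters by 0.5 percentage points, standard deviation

I build the teal flask up one process at a time. With the main step by itself, one partner takes one starting material to one target, so the 10 mM of partner in teal allows target up to:

50.0%

The second process is a drain I can't see. At 3.00 min teal has lost 33.1% of its starting material but shows 14.7% target, so 18.4% sits elsewhere. My number drops to that reading, which I take as the early end.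

The third process joins the late end, and red shows it. After 2.50 min red's starting material stays between 79.1% and 80.4%, while target falls from 11.0% to 6.8%. I call the first-order constant averaged over that fall the fade constant, the average fractional loss of target per minute once starting material stands still:

0.0641 /min

Red's flat last pair doesn't show a standstill, since the constant implies a fall of 0.79 percentage points there and each reading scatters by 0.5 points. Joining the two ends, I reckon teal's target at 25 min as:

3.59%

For starting material, red lost 7.84 mM on 10 mM of partner. That loss would leave teal 60.8%, so I place it between this and teal's last 66.9%.

The forecast differs from me on target: 9.5% target, 62% starting material and 0.1 mM partner, with “the system is finished well before 25 min”.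

The flask gives 3.81% target, 64.9% starting material and 0.148 mM partner.

    starting material + coupling partner ⇌ target (K = 290 /M, k = 27.0 /M/min)
    starting material + coupling partner ⇌ isomer of the product (K = 17000 /M, k = 10.0 /M/min)
    coupling partner + target → over-reaction product (k = 73.0 /M/min)
    target + catalyst ⇌ isomer of the product + catalyst, rate k4*[catalyst]*[target] forward; the back reaction follows from the equilibrium constant (k = 340 /M/min)

From teal's last reading to this result, target fades on average at 0.0614 /min, against the 0.0641 /min read from red. The neighbouring flask holds 0.10 mM of catalyst instead of 40 µM. Carrying over teal's reading, taken at 40 µM of catalyst, and red's constant, the same line again gives 3.59% for it. That neighbouring flask holds 2.77% target at 25 min, an average fade of 0.0759 /min when counted from the carried-over reading.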